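**Retrosynthetic overview**

1. Target ⇒ cut the aryl–CH2 bond of the methylene bridge. Ring B is used as an aryl iodide (electrophile) and the bridge carbon, beta to the ring A carbonyls, as a CH2–BF3K boron homoenolate (nucleophile). This inverts the usual formaldehyde-type union and is done by sp3–sp2 Suzuki–Miyaura coupling.
2. Boron homoenolate ⇒ propionylfilicinic acid + ICH2BF3K (C-alkylation at the one free ring CH).
3. Ring A (dearomatised triketone) ⇒ gem-dimethylation of 2,4,6-trihydroxypropiophenone.
4. Iodochromene ⇒ iodination of the 8-acetylchromene ⇒ 2,4,6-trihydroxyacetophenone + prenal.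
5. Ring order: ring A is set first on one branch; the pyran ring (ring C) is annulated onto aromatic ring B on the other; the union forms no ring.

Assumption: the target SMILES has no stereocentre (both sp3 ring carbons carry two identical methyls), so the compound is achiral and no enantiocontrol is needed; tautomers are written as in the target SMILES.

**Route**

Step 1
Reactants: 1 1-(2,4,6-trihydroxyphenyl)propan-1-one
Product: 3 3,5-dihydroxy-4,4-dimethyl-2-propanoylcyclohexa-2,5-dien-1-one (propionylfilicinic acid), via monomethyl ketone 2 (not isolated)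
Conditions: MeI (2.2 equiv), NaOMe (3.5 equiv), MeOH, 0 °C to rt
Reagents that add atoms: iodomethane (CI)
Why: Dearomatising double C-methylation of the acylphloroglucinol polyanion, in which the methyl-bearing carbon of 2 is the most nucleophilic site and is alkylated again to the gem-dimethyl triketone; no stereocentre is formed.

Step 2
Reactants: 3 propionylfilicinic acid; 4 potassium (iodomethyl)trifluoroborate
Product: 5 potassium trifluoro[(2,4-dihydroxy-3,3-dimethyl-6-oxo-5-propanoylcyclohexa-1,4-dien-1-yl)methyl]borate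
Conditions: KOt-Bu (2.1 equiv), t-BuOH/DMSO (3:1), 50 °C
Reagents that add atoms: none
Why: Proposed new method: the dianion of 3 has one nucleophilic ring CH, which should displace iodide from the tetracoordinate, non-Lewis-acidic ICH2BF3K by SN2 at carbon (soft iodide and protic cosolvent favour C- over O-alkylation, and the anionic BF3 group disfavours a second alkylation), the closest known reactions being nucleophilic substitution on potassium halomethyltrifluoroborates and C-alkylation of cyclic 1,3-dione enolates with primary iodides; boron ends up beta to both ring carbonyls, which makes 5 a homoenolate equivalent.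

Step 3
Reactants: 6 1-(2,4,6-trihydroxyphenyl)ethan-1-one; 7 3-methylbut-2-enal (1.1 equiv)
Product: 9 1-(5,7-dihydroxy-2,2-dimethyl-2H-chromen-8-yl)ethan-1-one, via oxatriene 8 (not isolated)
Conditions: ethylenediammonium diacetate (10 mol %), toluene/DMF (10:1), 100 °C
Reagents that add atoms: none
Why: Amine-salt-catalysed Knoevenagel condensation gives oxatriene 8, which closes by oxa-6π electrocyclisation onto the oxygen next to the acetyl-bearing carbon; the 6-acetyl regioisomer from closure onto the para oxygen also forms and is removed by chromatography.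

Step 4
Reactants: 9 1-(5,7-dihydroxy-2,2-dimethyl-2H-chromen-8-yl)ethan-1-one
Product: 10 1-(5,7-dihydroxy-6-iodo-2,2-dimethyl-2H-chromen-8-yl)ethan-1-one
Conditions: NIS (1.0 equiv), MeCN, −20 to 0 °C, dark
Reagents that add atoms: N-iodosuccinimide (O=C1CCC(=O)N1I)
Why: Electrophilic aromatic iodination at the only free ring position, which is flanked by two hydroxyls and far more nucleophilic than the chromene alkene.

Step 5
Reactants: 5 potassium trifluoroborate homoenolate (1.3 equiv); 10 iodochromene
Product: 11 2-[(8-acetyl-5,7-dihydroxy-2,2-dimethyl-2H-chromen-6-yl)methyl]-3,5-dihydroxy-4,4-dimethyl-6-propanoylcyclohexa-2,5-dien-1-one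
Conditions: Pd(OAc)2 (5 mol %), RuPhos (10 mol %), K2CO3 (7 equiv), 1,4-dioxane/H2O (4:1), degassed, 80 °C
Reagents that add atoms: none
Why: Suzuki–Miyaura sp3–sp2 coupling of a potassium beta-trifluoroborato ketone (boron homoenolate) with an aryl iodide, a known reaction type, in which zerovalent palladium inserts into the C–I bond of 10, the CH2–B carbon of 5 transmetalates after hydrolysis and reductive elimination forms the aryl–CH2 bond without beta-hydride loss because the neighbouring ring carbon carries no hydrogen; no stereocentre is formed.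

**Compound list**

1 | 1-(2,4,6-trihydroxyphenyl)propan-1-one | CCC(=O)c1c(O)cc(O)cc1O | starting material
2 | 1-(2,4,6-trihydroxy-3-methylphenyl)propan-1-one | CCC(=O)c1c(O)cc(O)c(C)c1O | intermediate
3 | 3,5-dihydroxy-4,4-dimethyl-2-propanoylcyclohexa-2,5-dien-1-one | CCC(=O)C1=C(O)C(C)(C)C(O)=CC1=O | intermediate
4 | potassium (iodomethyl)trifluoroborate | [K+].F[B-](F)(F)CI | starting material
5 | potassium trifluoro[(2,4-dihydroxy-3,3-dimethyl-6-oxo-5-propanoylcyclohexa-1,4-dien-1-yl)methyl]borate | [K+].CCC(=O)C1=C(O)C(C)(C)C(O)=C(C[B-](F)(F)F)C1=O | intermediate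
6 | 1-(2,4,6-trihydroxyphenyl)ethan-1-one | CC(=O)c1c(O)cc(O)cc1O | starting material
7 | 3-methylbut-2-enal | CC(C)=CC=O | starting material
8 | (6Z)-2-acetyl-3,5-dihydroxy-6-(3-methylbut-2-en-1-ylidene)cyclohexa-2,4-dien-1-one | CC(=O)C1=C(O)C=C(O)/C(=C/C=C(C)C)C1=O | intermediate
9 | 1-(5,7-dihydroxy-2,2-dimethyl-2H-chromen-8-yl)ethan-1-one | CC(=O)c1c(O)cc(O)c2C=CC(C)(C)Oc12 | intermediate
10 | 1-(5,7-dihydroxy-6-iodo-2,2-dimethyl-2H-chromen-8-yl)ethan-1-one | CC(=O)c1c(O)c(I)c(O)c2C=CC(C)(C)Oc12 | intermediate
11 | 2-[(8-acetyl-5,7-dihydroxy-2,2-dimethyl-2H-chromen-6-yl)methyl]-3,5-dihydroxy-4,4-dimethyl-6-propanoylcyclohexa-2,5-dien-1-one | CCC(=O)C1=C(O)C(C)(C)C(O)=C(Cc2c(O)c3c(c(C(C)=O)c2O)OC(C)(C)C=C3)C1=O | target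

**Totals and risks**

Total step count: 5. Longest linear sequence: 3 steps (1 → 3 → 5 → 11, or 6 → 9 → 10 → 11).

Steps most likely to fail:

- **Step 5 (key coupling).** The electrophile is an unprotected, very electron-rich di-ortho-hydroxy aryl iodide that can lose iodine, and the nucleophile is an acidic polyketone. The fallback sets out from 10 (with 5) and comes back at 11. Both phenols of 10 are capped (NaH, chloromethyl methyl ether, DMF, 0 °C) to give 1-[6-iodo-5,7-bis(methoxymethoxy)-2,2-dimethyl-2H-chromen-8-yl]ethan-1-one F1, an ordinary non-acidic aryl iodide. F1 is coupled with 5 under the same Pd(OAc)2/RuPhos conditions to give 2-{[8-acetyl-5,7-bis(methoxymethoxy)-2,2-dimethyl-2H-chromen-6-yl]methyl}-3,5-dihydroxy-4,4-dimethyl-6-propanoylcyclohexa-2,5-dien-1-one F2. The acetals are then removed with HCl in MeOH at 40 °C to give 11.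

- **Step 2 (borylmethylation).** O-alkylation or sluggish substitution at the alpha-boryl carbon could intervene. The fallback sets out from 3 and comes back at 5. Aminomethylation of 3 with dimethylmethylideneammonium iodide (MeCN, rt) gives 2-[(dimethylamino)methyl]-3,5-dihydroxy-4,4-dimethyl-6-propanoylcyclohexa-2,5-dien-1-one F3. Warming F3 with B2pin2, CuCl (5 mol %), Xantphos, NaOt-Bu (10 mol %) and MeOH in THF at 50 °C releases the exo-methylene enone by loss of dimethylamine, and copper–boryl conjugate addition gives 3,5-dihydroxy-4,4-dimethyl-6-propanoyl-2-[(4,4,5,5-tetramethyl-1,3,2-dioxaborolan-2-yl)methyl]cyclohexa-2,5-dien-1-one F4. Aqueous KHF2 in MeOH converts F4 into 5.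

- **Step 3 (chromene regiochemistry).** Ring closure can go onto either oxygen flanking the new C–C bond, and bis-annulation is possible. The fallback sets out from 6 and comes back at 9. Selective silylation of the para hydroxyl (TBSCl 1.0 equiv, imidazole, DMF, 0 °C) gives 1-[4-(tert-butyldimethylsilyloxy)-2,6-dihydroxyphenyl]ethan-1-one F5. Chromenylation of F5 with 7 under the step 3 conditions can only close onto an oxygen ortho to the acetyl group, giving 1-[5-(tert-butyldimethylsilyloxy)-7-hydroxy-2,2-dimethyl-2H-chromen-8-yl]ethan-1-one F6. Tetrabutylammonium fluoride with AcOH in THF at 0 °C then gives 9.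

**Further compounds**

F1 | step 5 | 1-[6-iodo-5,7-bis(methoxymethoxy)-2,2-dimethyl-2H-chromen-8-yl]ethan-1-one | CC(=O)c1c(OCOC)c(I)c(OCOC)c2C=CC(C)(C)Oc12
F2 | step 5 | 2-{[8-acetyl-5,7-bis(methoxymethoxy)-2,2-dimethyl-2H-chromen-6-yl]methyl}-3,5-dihydroxy-4,4-dimethyl-6-propanoylcyclohexa-2,5-dien-1-one | CCC(=O)C1=C(O)C(C)(C)C(O)=C(Cc2c(OCOC)c3C=CC(C)(C)Oc3c(C(C)=O)c2OCOC)C1=O
F3 | step 2 | 2-[(dimethylamino)methyl]-3,5-dihydroxy-4,4-dimethyl-6-propanoylcyclohexa-2,5-dien-1-one | CCC(=O)C1=C(O)C(C)(C)C(O)=C(CN(C)C)C1=O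
F4 | step 2 | 3,5-dihydroxy-4,4-dimethyl-6-propanoyl-2-[(4,4,5,5-tetramethyl-1,3,2-dioxaborolan-2-yl)methyl]cyclohexa-2,5-dien-1-one | CCC(=O)C1=C(O)C(C)(C)C(O)=C(CB2OC(C)(C)C(C)(C)O2)C1=O
F5 | step 3 | 1-[4-(tert-butyldimethylsilyloxy)-2,6-dihydroxyphenyl]ethan-1-one | CC(=O)c1c(O)cc(O[Si](C)(C)C(C)(C)C)cc1O
F6 | step 3 | 1-[5-(tert-butyldimethylsilyloxy)-7-hydroxy-2,2-dimethyl-2H-chromen-8-yl]ethan-1-one | CC(=O)c1c(O)cc(O[Si](C)(C)C(C)(C)C)c2C=CC(C)(C)Oc12
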